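Slowness is what these runs show first: the north-west run reads 0% product at 15.0 min and has reached 8.6% of its substrate by 2 h.

| flask | substrate | reagent | remark | time |
|---|---|---|---|---|
| north-west | 20 mM | 26 mM | run made earlier |  |
| west | 28 mM | 26 mM | run made earlier |  |
| south-west | 44 mM | 26 mM | run made earlier |  |
| south-east | 20 mM | 13 mM | run made earlier |  |
| grey | 20 mM | 26.0 mM | one stirred flow tank at steady state, fed with the mixture as stated, mean residence time 3.0 h |  |
| ochre | 20 mM (fed, over 3.00 h) | 26.0 mM | a stirred flask in which substrate is dosed at a steady rate over 3.00 h without added volume, worked up at 3.0 h | 3.0 h |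
| teal | 20 mM | 26.0 mM | everything together in a closed stirred flask, run for 3.0 h | 3.0 h |
| blue | 20 mM | 26.0 mM | a single well-mixed tank run continuously and read at steady state, 9.00 h in it on average |  |

north-west run (percent of the substrate charged)

| time / min | product / % |
|---|---|
| 15.0 | 0 |
| 30.0 | 0.9 |
| 50.0 | 1.6 |
| 60.0 | 2.1 |
| 80.0 | 4.9 |
| 90.0 | 4.6 |
| 120 | 8.6 |

west run (percent of the substrate charged)

| time / h | product / % |
|---|---|
| 0.133 | 0 |
| 0.333 | 0.7 |
| 0.667 | 1.2 |
| 1.00 | 2.7 |
| 1.33 | 4.4 |
| 2.00 | 7.2 |
| 2.50 | 11.4 |

south-west run (percent of the substrate charged)

| time / h | product / % |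
|---|---|
| 0.133 | 0 |
| 0.333 | 0.3 |
| 0.667 | 0.5 |
| 1.00 | 1.4 |
| 1.33 | 2.9 |
| 2.00 | 5.3 |
| 2.50 | 8.8 |

south-east run (percent of the substrate charged)

| time / h | product / % |
|---|---|
| 0.200 | 0.9 |
| 0.333 | 0 |
| 0.667 | 0.1 |
| 1.33 | 3.0 |
| 2.50 | 8.2 |

(each reading ± 0.5 percentage points)

- the stated concentrations are those of everything mixed, before any reaction; amounts are the same in each set-up
- the earlier runs were read with a standard deviation of 0.5 percentage points
- the feed brings no volume worth counting
- the earlier runs were made in a closed, stirred flask
- a reading or a percentage of product counts all its forms, free or not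

- the set-up with the highest amount of product at the outlet or at the end, in percent of the substrate put in ("none" if the first two lie within 2 percentage points) (grey / ochre / teal / blue / none)
- amount of product at the outlet or at the end, in percent of the substrate put in, grey
- amount of product at the outlet or at the end, in percent of the substrate put in, ochre
- amount of product at the outlet or at the end, in percent of the substrate put in, teal
- amount of product at the outlet or at the end, in percent of the substrate put in, blue

Two chemists at the blackboard read this lag differently, and both reckon with the fraction left.

The second chemist says product feeds itself, like a fire. From 2.1% at 1 h to 8.6% at 2 h, the north-west run grows with a constant g of 1.41 h⁻¹. In a burning tank with mean residence time τ, the fraction left is 1/(gτ), so grey gives 76.4% and blue 92.1%.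

The first chemist says material stands in a queue. She assumes quick capture by reagent, then two equal stages in a row, with k, the share of a stage's content handed on per hour. The fraction left, not yet through, is L = (1 + kt)·e^(−kt) in a closed flask, while in a tank each stage hands on kτ/(1 + kτ), so the two together pass that share squared. Solving for the fraction made, F, gives roughly kt = s/(1 − s/3), with s = √(2F). The north-west reading then gives k = 0.241 h⁻¹, with the scatter of that reading.

Her test uses the readings at 2.50 h, divided by the share reagent can capture. West gives 12.3%, south-west 14.9% and south-east 12.6%, against 12.3% from L.

Her figures are 83.7% left in teal, so 16.3% made; grey 17.6%; blue 46.8%. Substrate goes into ochre at a steady rate over 3.00 h, so she averages her fraction made over portions aged from zero up to 3.00 h, which gives ochre 6.13%, less than teal.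

The fire keeps the closed flask up to 2 h: its curve passes through the two readings it was drawn from, and L gives 2.48% at 1 h, so there neither view beats the other.

The forecast, hedged towards the fire, names blue best with grey 45%, ochre 14%, teal 19% and blue 75%, since “the tank holds product and ignites”.

    substrate + reagent → intermediate A (k = 320 M⁻¹ h⁻¹)
    intermediate A → intermediate B (k = 0.530 h⁻¹)
    intermediate B → product (k = 0.160 h⁻¹)
    substrate + product ⇌ idle adduct, settled at all times (K = 18.0 M⁻¹)

The flasks give blue as best: grey 17.6%, ochre 6.83%, teal 18.1%, blue 46.2%, which is the queue's pattern. In teal at 3.00 h, intermediate B holds 58.5% and intermediate A 23.4% of the substrate charged. Left for 30.0 h, teal has L = 0.596%, so k gives 99.4% product, and the flask gives 98.8%.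

A neighbour of teal has 6.5 mM of reagent, which is now the limiting reagent. It can capture 32.5% of the substrate, and with the same L the reckoning gives 5.31% product. The computed flask gives 5.98%, with 66.3% of the substrate still there.

All runs are calculated from invented constants.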